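# Proposal: (S)-Glabrol by iridium allylic etherification and enol ether ring-closing metathesis

Prenyl means 3-methylbut-2-en-1-yl throughout, and flavanone numbering is used (O1, C2, C3, C4, C4a, C5–C8, C8a; ring B primed).

## The problem

Glabrol (20) is a (2S)-flavanone. Ring A is resorcinol-derived, with a hydroxyl at C7 and a prenyl group at C8, and is fused through O1 and the C4 carbonyl to the dihydropyranone ring C. C2 carries ring B, which has a hydroxyl at C4' and a prenyl group at C3'.

C2 is the only stereocenter, so no other element of the molecule can control it; a catalyst or reagent has to set it. It is also fragile. It is benzylic, alpha to O1 and beta to the ketone, so base opens ring C by retro-oxa-Michael reaction to an achiral 2'-hydroxychalcone. Acid can ionise the C2–O1 bond with help from the para oxygen of ring B. Once set, C2 should therefore see only near-neutral conditions.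

Both prenyl groups sit ortho to a phenol. Strong acid cyclises them to 2,2-dimethylchromans, and hydrogenation and oxidants are excluded. The C8 prenyl group lies between O1 and O7 and has to be told apart from C6.

The feature that opens the route is that C3 and C4 are the only ring C atoms between C2 and ring A. In the enol form of the ketone they are joined by a C3=C4 double bond, flanked by C2 (which can carry a vinyl group) and ring A (which can carry the enol ether of an acetyl group). Cutting there leaves an acyclic aryl ether whose O1–C2 bond is a branched allylic C–O bond.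

## Retrosynthesis

**20 from 19.** The last operation only frees O4' from its methoxymethyl ether. This acetal is chosen because it survives base, hydride, amide base, the ruthenium carbene and heat. It comes off with dilute protic acid only after the acid-labile tertiary allyl ether has been used up.

**19 from 17.** The C8–prenyl bond is cut and the prenyl unit is returned to O7 as a 1,1-dimethylallyl ether, the retron of an aromatic Claisen rearrangement. Carrying the C8 prenyl group from the start was considered and set aside. It would give the C2 vinyl group a second metathesis partner (closure of a seven-membered oxepine) and would crowd the phenol that has to be etherified. The forward step must deliver the allyl unit to C8 and not C6, at a temperature that leaves C2 alone.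

**17 from 16, and 16 from 15 (the strategic cut).** Flavanone 17 is the hydrolysis product of cyclic silyl enol ether 16. In 16 the C3=C4 bond is disconnected by ring-closing metathesis to the acyclic diene 15, which has a vinyl group on C2 and a silyl enol ether on ring A.

- The neighbouring cut at C2–C3 or O1–C2 by aldol and oxa-Michael chemistry sets C2 in a reversible conjugate addition.
- The cut at O1–C8a needs a C–O coupling at a doubly flanked aryl position.
- The metathesis cut closes the ring under neutral conditions with C2 already fixed and the ketone masked, so neither ring-opening nor ionisation has a pathway.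

Precursor 15 is acyclic with one stereocenter. The forward reaction must close a six-membered ring onto a 1,1-disubstituted, electron-rich alkene faster than any other alkene reacts.

**15 from 13.** The enol ether comes from methyl ketone 13 by O-silylation of its enolate. Only the acetyl methyl group is enolisable. A basic protocol is asked for, since a silyl triflate could ionise the doubly activated C–O bond at the stereocenter.

**13 from 11 and 7.** Cutting O1–C2 gives phenol 11 and the linear cinnamyl carbonate 7. The forward step is a branched-selective, enantioselective allylic etherification with [Ir(cod)Cl]2 and a chiral phosphoramidite. This is preferred over displacement at a secondary benzylic, allylic alcohol, which tends to ionise. It is also preferred over palladium allylation, which favours the linear ether. The step is convergent and is the only one that creates chirality.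

**11 from 10, and 10 from 8 and 9.** A tertiary allyl aryl ether cannot be made by direct displacement, so O4 of 8 is alkylated with the tertiary propargylic chloride 9 and the alkyne 10 is semi-hydrogenated. O4 reacts in preference to O2 because the O2 hydrogen is tied to the acetyl carbonyl.

**7 from 6, 5, 4, 3, and from 1 and 2.** The carbonate comes from allylic alcohol 6. Alcohol 6 comes from ester 5 by hydride reduction, and 5 from aldehyde 4 by a two-carbon Wittig extension. Aldehyde 4 is the protected form of 3, which is made by ortho C-prenylation of 1 with 2.

## Roads not taken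

**Alternative 1:** The cut is at C2–C3 and O1–C8a, with ring A arriving as a non-aromatic six-membered ring. The bis(silyloxy) diene A1 would add through its terminal methylene to the ring B aldehyde A2 under Ti(OiPr)4 and BINOL. Acid would then condense the new hydroxyl onto C8a to give the tetrahydrochromenone A3, and ring A would be dehydrogenated and both protecting groups removed to reach 20.
- Merits: a C–C bond and the stereocenter form in one catalytic event. The C8 prenyl group is placed while ring A is still an alicyclic 1,3-dicarbonyl unit, so its position is beyond doubt. In this respect it is better than the chosen plan, which relies on the regiochemistry of a Claisen shift.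
- Weak points: the asymmetric aldol has its precedent with acyclic acetoacetate-type dienes, not with a diene cross-conjugated into a ring. The acid condensation passes through a beta-hydroxy ketone that can dehydrate to an enone, which would re-close without control. Aromatising ring A in A3 needs an oxidant that spares two prenyl groups and does not carry on to the flavone. The pivalate has to be removed by a nucleophile or base in the presence of the base-sensitive flavanone.
- Comparison: the chosen plan keeps ring A aromatic throughout and never needs an oxidant. Against the better regiocontrol of this road it sets a stereocenter that is formed in a well-studied reaction class and is then never exposed to acid or base strong enough to open ring C.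

**Alternative 2:** The cut is at O1–C8a. The (1S) bromo alcohol A4 would cyclise under Pd(OAc)2, a bulky biaryl di-tert-butylphosphine and Cs2CO3 to the C4-silyloxy flavan A5. Desilylation, oxidation at C4 and removal of two acetals would follow.
- Merits: C2 would come from a reliable asymmetric carbonyl reduction. Both prenyl groups are in place from the start, so there is no regiochemical question, no metathesis and no heating step. On regiochemistry and thermal mildness this road is as good as or better than the chosen one.
- Weak points: the bromide in A4 is flanked by the C8 prenyl group and the C4a side chain, the hardest case for C–O reductive elimination. The secondary benzylic alkoxide on palladium can undergo beta-hydride elimination, giving a ketone and a debrominated arene. C4 is a second, unneeded stereocenter until it is oxidised. The oxidation state at C4 has to be adjusted after ring closure, so the sequence is no shorter.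
- Comparison: the chosen plan joins two simple fragments and creates chirality in the same step, and it closes the ring at an unhindered site under neutral conditions.

**Alternative 3:** The cut is at C4–C4a and O1–C8a. Lithiated A6 (from bromine–lithium exchange) would attack the carbonyl of the (S)-beta-lactone A7. The released C2 alkoxide would then displace the ortho fluoride to give the protected flavanone A8, two deprotections from 20.
- Merits: this is the shortest road. Two ring bonds form in one flask, the C2–O bond is never broken, and the prenyl positions are fixed. In step count and regiocontrol it is better than the chosen plan.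
- Weak points: ortho-fluoro aryllithiums decompose by loss of fluoride unless kept very cold. The pivalate of A7 and the newly formed ketone are competing electrophiles. The beta-alkoxide of an aryl ketone in a strongly basic medium can undergo retro-aldol cleavage or elimination to the enone, which would re-close as a racemate. A 4-aryl beta-lactone with a para-oxygenated aryl group ionises and decarboxylates readily and is not easily made in high enantiomeric purity. The final ester cleavage again needs base.
- Comparison: this road stacks several fragile events on one step. The chosen plan is longer, but each operation has close precedent and C2 meets no strong base after it is set.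

Key step: step 10

## Assumptions

- Compounds 1, 2, 8 and 9 are commercial.
- L denotes the BINOL-derived phosphoramidite with an N,N-bis(1-phenylethyl)amino group. Its (Sa,Sc,Sc) enantiomer is taken to give the (S)-configured branched ether, by analogy with the established sense of induction for cinnamyl carbonates and aryloxides. If the sense proves opposite for this pair, the enantiomeric ligand is used.

## Route

Step 1
Reactants: 1 4-hydroxybenzaldehyde; 2 prenyl bromide
Product: 3 4-hydroxy-3-prenylbenzaldehyde
Conditions: KOH, H2O, rt
Reagents that add atoms: none
Why: Phenoxide C-alkylation: in water the potassium phenoxide is hydrogen-bonded at oxygen, so the allylic bromide attacks the ring carbon ortho to the oxide, the para position being blocked by the formyl group. O-Prenyl and bis-prenyl by-products are expected and are removed by chromatography, so only modest efficiency is expected of this cheap opening step.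

Step 2
Reactants: 3 4-hydroxy-3-prenylbenzaldehyde
Product: 4 4-(methoxymethoxy)-3-prenylbenzaldehyde
Conditions: MOMCl, iPr2NEt, CH2Cl2, 0 °C to rt
Reagents that add atoms: chloromethyl methyl ether, COCCl
Why: O-Alkylation of the phenol with a reactive alpha-chloro ether and a hindered amine base (Williamson-type etherification). The acetal tolerates every later reagent up to the final acid step.

Step 3
Reactants: 4 4-(methoxymethoxy)-3-prenylbenzaldehyde
Product: 5 ethyl (2E)-3-[4-(methoxymethoxy)-3-prenylphenyl]prop-2-enoate
Conditions: Ph3P=CHCO2Et, toluene, 80 °C
Reagents that add atoms: ethyl (triphenylphosphoranylidene)acetate, CCOC(=O)C=P(c1ccccc1)(c1ccccc1)c1ccccc1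
Why: Wittig olefination with a stabilised ylide, which gives the E enoate. No external base is present.

Step 4
Reactants: 5 ethyl (2E)-3-[4-(methoxymethoxy)-3-prenylphenyl]prop-2-enoate
Product: 6 (2E)-3-[4-(methoxymethoxy)-3-prenylphenyl]prop-2-en-1-ol
Conditions: iBu2AlH, CH2Cl2, −78 °C
Reagents that add atoms: none
Why: 1,2-Reduction of the enoate by two hydride equivalents at low temperature gives the allylic alcohol. The acetal and the isolated trisubstituted alkene are inert.

Step 5
Reactants: 6 (2E)-3-[4-(methoxymethoxy)-3-prenylphenyl]prop-2-en-1-ol
Product: 7 methyl (2E)-3-[4-(methoxymethoxy)-3-prenylphenyl]prop-2-en-1-yl carbonate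
Conditions: ClCO2Me, pyridine, CH2Cl2, 0 °C
Reagents that add atoms: methyl chloroformate, COC(=O)Cl
Why: Acylation of the primary allylic alcohol. The linear methyl carbonate is the standard electrophile for iridium allylic substitution because its leaving group breaks down to carbon dioxide and methoxide.

Step 6
Reactants: 8 2,4-dihydroxyacetophenone; 9 3-chloro-3-methylbut-1-yne
Product: 10 1-[2-hydroxy-4-(2-methylbut-3-yn-2-yloxy)phenyl]ethanone
Conditions: K2CO3, KI (cat.), CuI (cat.), acetone, reflux
Reagents that add atoms: none
Why: Copper-assisted propargylic substitution of the tertiary chloride by the phenoxide. The 2-hydroxyl is hydrogen-bonded to the acetyl carbonyl and less acidic, so only O4 is alkylated.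

Step 7
Reactants: 10 1-[2-hydroxy-4-(2-methylbut-3-yn-2-yloxy)phenyl]ethanone
Product: 11 1-[2-hydroxy-4-(2-methylbut-3-en-2-yloxy)phenyl]ethanone
Conditions: H2 (1 atm), Pd/CaCO3 (Pb(OAc)2-poisoned), quinoline, EtOAc, rt
Reagents that add atoms: none
Why: Semi-hydrogenation of the terminal alkyne on poisoned palladium stops at the alkene. Room temperature keeps the 1,1-dimethylallyl ether from rearranging early.

Step 8
Reactants: 11 1-[2-hydroxy-4-(2-methylbut-3-en-2-yloxy)phenyl]ethanone; 7 methyl (2E)-3-[4-(methoxymethoxy)-3-prenylphenyl]prop-2-en-1-yl carbonate
Product: 13 1-{2-[(1S)-1-(4-(methoxymethoxy)-3-prenylphenyl)prop-2-en-1-yloxy]-4-(2-methylbut-3-en-2-yloxy)phenyl}ethanone, via sodium aryloxide 12 (not isolated)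
Conditions: NaH, THF, 0 °C; then 7, [Ir(cod)Cl]2 (2 mol%), (Sa,Sc,Sc)-L (4 mol%), THF, 25–40 °C
Reagents that add atoms: none
Why: Iridium-catalysed asymmetric allylic etherification: the cyclometalated iridium–phosphoramidite complex ionises the linear carbonate to an allyl complex, and the aryloxide (used in excess) attacks the aryl-substituted terminus to give the branched ether. The ligand controls which face is attacked and so sets the S configuration of the future C2. The reaction is stopped at full conversion so that the product is not re-ionised.

Step 9
Reactants: 13 1-{2-[(1S)-1-(4-(methoxymethoxy)-3-prenylphenyl)prop-2-en-1-yloxy]-4-(2-methylbut-3-en-2-yloxy)phenyl}ethanone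
Product: 15 tert-butyldimethylsilyl enol ether of 13, that is tert-butyl{1-[2-((1S)-1-(4-(methoxymethoxy)-3-prenylphenyl)prop-2-en-1-yloxy)-4-(2-methylbut-3-en-2-yloxy)phenyl]ethenyloxy}dimethylsilane, via potassium enolate 14 (not isolated)
Conditions: KN(SiMe3)2, THF, −78 °C; then TBSCl, −78 to 0 °C
Reagents that add atoms: tert-butyldimethylsilyl chloride, CC(C)(C)[Si](C)(C)Cl
Why: Kinetic deprotonation of the only enolisable position and O-silylation of the enolate (silyl enol ether formation). The basic protocol avoids a silyl triflate that could ionise the benzylic, allylic C–O bond at the stereocenter, which is untouched.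

Step 10
Reactants: 15 tert-butyldimethylsilyl enol ether of 13
Product: 16 (2S)-4-(tert-butyldimethylsilyloxy)-2-[4-(methoxymethoxy)-3-prenylphenyl]-7-(2-methylbut-3-en-2-yloxy)-2H-chromene
Conditions: (H2IMes)(PCy3)Cl2Ru=CHPh (second-generation Grubbs catalyst, 10 mol%), toluene (0.005 M), Ar sparge, 60 °C
Reagents that add atoms: none
Why: Ring-closing metathesis: the ruthenium benzylidene exchanges with the least hindered alkene, the vinyl group on C2, to place the alkylidene at the future C3. A [2+2] addition to the enol ether methylene gives a ruthenacyclobutane, and cycloreversion releases the C3=C4 bond and Ru=CH2, which carries the chain with loss of ethylene. The closest known reaction type is the ring-closing metathesis of silyl enol ethers of methyl ketones bearing a terminal alkene to cyclic silyl enol ethers, together with enol ether metathesis to chromenes. Ring C closes as a six-membered ring with an endocyclic double bond whose geometry is fixed by the ring. No stereocenter is formed, and C2 keeps its configuration because no bond to it is made or broken and the medium is neutral. The step needs chemoselectivity among four alkenes. The enol ether reacts only intramolecularly. The ring B prenyl group is trisubstituted and could close only a meta-bridged ring. The O7 allyl ether has a quaternary allylic carbon and could close only a strained medium ring. High dilution and removal of ethylene suppress cross-metathesis. The C8 prenyl group is absent at this stage, so no seven-membered closure competes.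

Step 11
Reactants: 16 (2S)-4-(tert-butyldimethylsilyloxy)-2-[4-(methoxymethoxy)-3-prenylphenyl]-7-(2-methylbut-3-en-2-yloxy)-2H-chromene
Product: 17 (2S)-2-[4-(methoxymethoxy)-3-prenylphenyl]-7-(2-methylbut-3-en-2-yloxy)chroman-4-one
Conditions: Bu4NF, AcOH, THF, 0 °C
Reagents that add atoms: none
Why: Buffered desilylation of the silyl enol ether: fluoride attacks silicon while acetic acid protonates C3, so the ketone appears without a long-lived enolate that could expel O1. The tertiary allyl ether and the acetal are not affected.

Step 12
Reactants: 17 (2S)-2-[4-(methoxymethoxy)-3-prenylphenyl]-7-(2-methylbut-3-en-2-yloxy)chroman-4-one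
Product: 19 (2S)-7-hydroxy-2-[4-(methoxymethoxy)-3-prenylphenyl]-8-prenylchroman-4-one, via ortho-dienone 18 (not isolated)
Conditions: xylene, 130 °C
Reagents that add atoms: none
Why: Aromatic Claisen rearrangement: a [3,3] shift moves the allyl terminus from O7 to C8 and the dienone tautomerises to the phenol. The gem-dimethyl group lowers the temperature needed. C8 is expected to be favoured, as in other 7-allyloxy benzopyranones where the C7–C8 bond has the higher double-bond character. The neutral, non-polar medium gives C2 no pathway for ring-opening.

Step 13
Reactants: 19 (2S)-7-hydroxy-2-[4-(methoxymethoxy)-3-prenylphenyl]-8-prenylchroman-4-one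
Product: 20 glabrol, (2S)-7-hydroxy-2-(4-hydroxy-3-prenylphenyl)-8-prenylchroman-4-one
Conditions: HCl (1 M in MeOH), rt to 40 °C
Reagents that add atoms: none
Why: Acid-catalysed acetal exchange with methanol frees the phenol. Dilute acid and short contact should spare the two ortho-prenyl phenols and the flavanone, whose ring-opening needs base or hot acid.

## Compound list

1 | 4-hydroxybenzaldehyde | O=Cc1ccc(O)cc1 | starting material
2 | prenyl bromide (1-bromo-3-methylbut-2-ene) | CC(C)=CCBr | starting material
3 | 4-hydroxy-3-prenylbenzaldehyde | CC(C)=CCc1cc(C=O)ccc1O | intermediate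
4 | 4-(methoxymethoxy)-3-prenylbenzaldehyde | CC(C)=CCc1cc(C=O)ccc1OCOC | intermediate
5 | ethyl (2E)-3-[4-(methoxymethoxy)-3-prenylphenyl]prop-2-enoate | CCOC(=O)/C=C/c1ccc(OCOC)c(CC=C(C)C)c1 | intermediate
6 | (2E)-3-[4-(methoxymethoxy)-3-prenylphenyl]prop-2-en-1-ol | OC/C=C/c1ccc(OCOC)c(CC=C(C)C)c1 | intermediate
7 | methyl (2E)-3-[4-(methoxymethoxy)-3-prenylphenyl]prop-2-en-1-yl carbonate | COC(=O)OC/C=C/c1ccc(OCOC)c(CC=C(C)C)c1 | intermediate
8 | 2,4-dihydroxyacetophenone | CC(=O)c1ccc(O)cc1O | starting material
9 | 3-chloro-3-methylbut-1-yne | CC(C)(Cl)C#C | starting material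
10 | 1-[2-hydroxy-4-(2-methylbut-3-yn-2-yloxy)phenyl]ethanone | CC(=O)c1ccc(OC(C)(C)C#C)cc1O | intermediate
11 | 1-[2-hydroxy-4-(2-methylbut-3-en-2-yloxy)phenyl]ethanone | CC(=O)c1ccc(OC(C)(C)C=C)cc1O | intermediate
12 | sodium 2-acetyl-5-(2-methylbut-3-en-2-yloxy)phenolate | CC(=O)c1ccc(OC(C)(C)C=C)cc1[O-].[Na+] | intermediate
13 | 1-{2-[(1S)-1-(4-(methoxymethoxy)-3-prenylphenyl)prop-2-en-1-yloxy]-4-(2-methylbut-3-en-2-yloxy)phenyl}ethanone | C=C[C@H](Oc1cc(OC(C)(C)C=C)ccc1C(C)=O)c1ccc(OCOC)c(CC=C(C)C)c1 | intermediate
14 | potassium enolate of 13 | C=C[C@H](Oc1cc(OC(C)(C)C=C)ccc1C(=C)[O-])c1ccc(OCOC)c(CC=C(C)C)c1.[K+] | intermediate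
15 | tert-butyldimethylsilyl enol ether of 13 | C=C[C@H](Oc1cc(OC(C)(C)C=C)ccc1C(=C)O[Si](C)(C)C(C)(C)C)c1ccc(OCOC)c(CC=C(C)C)c1 | intermediate
16 | (2S)-4-(tert-butyldimethylsilyloxy)-2-[4-(methoxymethoxy)-3-prenylphenyl]-7-(2-methylbut-3-en-2-yloxy)-2H-chromene | CC(C)=CCc1cc([C@@H]2C=C(O[Si](C)(C)C(C)(C)C)c3ccc(OC(C)(C)C=C)cc3O2)ccc1OCOC | intermediate
17 | (2S)-2-[4-(methoxymethoxy)-3-prenylphenyl]-7-(2-methylbut-3-en-2-yloxy)chroman-4-one | CC(C)=CCc1cc([C@@H]2CC(=O)c3ccc(OC(C)(C)C=C)cc3O2)ccc1OCOC | intermediate
18 | (2S)-2-[4-(methoxymethoxy)-3-prenylphenyl]-8-prenyl-2,3-dihydro-4H-chromene-4,7(8H)-dione (C8 epimers) | CC(C)=CCc1cc([C@@H]2CC(=O)C3=C(O2)C(CC=C(C)C)C(=O)C=C3)ccc1OCOC | intermediate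
19 | (2S)-7-hydroxy-2-[4-(methoxymethoxy)-3-prenylphenyl]-8-prenylchroman-4-one | CC(C)=CCc1cc([C@@H]2CC(=O)c3ccc(O)c(CC=C(C)C)c3O2)ccc1OCOC | intermediate
20 | glabrol, (2S)-7-hydroxy-2-(4-hydroxy-3-prenylphenyl)-8-prenylchroman-4-one | CC(C)=CCc1cc([C@@H]2CC(=O)c3ccc(O)c(CC=C(C)C)c3O2)ccc1O | target

## Step count and risk

Total step count: 13. Longest linear sequence: 11 (steps 1–5, then 8–13); steps 6 and 7 form the two-step side branch.

**Step 10 (key step).**
- What may go wrong: the ruthenium methylidene can add to the enol ether in the unproductive sense and rest as a heteroatom-stabilised carbene, arresting the catalyst. Closure onto the hindered 1,1-disubstituted alkene may also be slow enough that cross-metathesis with the ring B prenyl group intervenes. A ruthenium hydride could move the C2 vinyl group into conjugation and erase the stereocenter. The silyl enol ether can also hydrolyse on handling.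
- Fallback: this sets out from 4 and 11 and returns at 17, giving up metathesis. Claisen–Schmidt condensation of 11 with 4 (KOH, EtOH) should give the chalcone (2E)-1-[2-hydroxy-4-(2-methylbut-3-en-2-yloxy)phenyl]-3-[4-(methoxymethoxy)-3-prenylphenyl]prop-2-en-1-one F1. F1 would be cyclised to 17 by an intramolecular oxa-Michael addition under a cinchona-alkaloid-derived amine–thiourea catalyst. Lower enantiomeric purity is to be expected from this route, so the product would need enrichment by crystallisation or chiral chromatography.

**Step 8.**
- What may go wrong: the chelated, electron-poor aryloxide may attack the allyl complex slowly. The product is itself an allylic aryl ether with an electron-rich aryl group and a good leaving group, so re-ionisation can erode both the branched selectivity and the enantiomeric purity.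
- Fallback: this sets out from 4 and 11 and returns at 13. Vinylmagnesium bromide adds to 4 to give racemic 1-[4-(methoxymethoxy)-3-prenylphenyl]prop-2-en-1-ol F2. Acylation with vinyl acetate and Candida antarctica lipase B converts the R enantiomer to (1R)-1-[4-(methoxymethoxy)-3-prenylphenyl]prop-2-en-1-yl acetate F3 and leaves (1S)-1-[4-(methoxymethoxy)-3-prenylphenyl]prop-2-en-1-ol F4. F4 is converted (n-BuLi, Boc2O) to tert-butyl (1S)-1-[4-(methoxymethoxy)-3-prenylphenyl]prop-2-en-1-yl carbonate F5. F5 reacts with 11 under [Cp*Ru(MeCN)3]PF6 catalysis, a branched-selective allylic etherification that proceeds with net retention, to give 13.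

**Step 12.**
- What may go wrong: migration to C6 may compete with migration to C8, since no chelate fixes the bonds of ring A in the flavanone. Prolonged heating may also cause partial loss of configuration at C2.
- Fallback: this sets out from 11 and returns at 19. Heating 11 (xylene, 130 °C) gives 1-[2,4-dihydroxy-3-prenylphenyl]ethanone F6; here the hydrogen bond between the 2-hydroxyl and the acetyl group directs the shift to the carbon between the two oxygens. Claisen–Schmidt condensation of F6 with 4 (excess KOH, EtOH) gives (2E)-1-(2,4-dihydroxy-3-prenylphenyl)-3-[4-(methoxymethoxy)-3-prenylphenyl]prop-2-en-1-one F7. F7 is cyclised to 19 by the amine–thiourea catalysed oxa-Michael addition named under step 10. Regiochemistry is then secure, at the price of a less selective way of setting C2.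

**Step 13.**
- What may go wrong: acid can cyclise an ortho-prenyl phenol to a 2,2-dimethylchroman or add across a prenyl double bond. Slow acid-mediated opening of ring C would lower the enantiomeric purity.
- Fallback: this sets out from 19 and returns at 20. Treatment with TMSOTf and 2,2'-bipyridyl in CH2Cl2 at 0 °C transfers silicon to the acetal oxygen under non-protic, buffered conditions and should give (2S)-8-prenyl-2-[3-prenyl-4-(trimethylsilyloxy)phenyl]-7-(trimethylsilyloxy)chroman-4-one F8. Addition of water then hydrolyses both aryl silyl ethers to 20.

## Further compounds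

F1 | step 10 | (2E)-1-[2-hydroxy-4-(2-methylbut-3-en-2-yloxy)phenyl]-3-[4-(methoxymethoxy)-3-prenylphenyl]prop-2-en-1-one | CC(C)=CCc1cc(/C=C/C(=O)c2ccc(OC(C)(C)C=C)cc2O)ccc1OCOC
F2 | step 8 | racemic 1-[4-(methoxymethoxy)-3-prenylphenyl]prop-2-en-1-ol | C=CC(O)c1ccc(OCOC)c(CC=C(C)C)c1
F3 | step 8 | (1R)-1-[4-(methoxymethoxy)-3-prenylphenyl]prop-2-en-1-yl acetate | C=C[C@@H](OC(C)=O)c1ccc(OCOC)c(CC=C(C)C)c1
F4 | step 8 | (1S)-1-[4-(methoxymethoxy)-3-prenylphenyl]prop-2-en-1-ol | C=C[C@H](O)c1ccc(OCOC)c(CC=C(C)C)c1
F5 | step 8 | tert-butyl (1S)-1-[4-(methoxymethoxy)-3-prenylphenyl]prop-2-en-1-yl carbonate | C=C[C@H](OC(=O)OC(C)(C)C)c1ccc(OCOC)c(CC=C(C)C)c1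
F6 | step 12 | 1-[2,4-dihydroxy-3-prenylphenyl]ethanone | CC(=O)c1ccc(O)c(CC=C(C)C)c1O
F7 | step 12 | (2E)-1-(2,4-dihydroxy-3-prenylphenyl)-3-[4-(methoxymethoxy)-3-prenylphenyl]prop-2-en-1-one | CC(C)=CCc1cc(/C=C/C(=O)c2ccc(O)c(CC=C(C)C)c2O)ccc1OCOC
F8 | step 13 | (2S)-8-prenyl-2-[3-prenyl-4-(trimethylsilyloxy)phenyl]-7-(trimethylsilyloxy)chroman-4-one | CC(C)=CCc1cc([C@@H]2CC(=O)c3ccc(O[Si](C)(C)C)c(CC=C(C)C)c3O2)ccc1O[Si](C)(C)C
A1 | alternative 1 | 4-(methoxymethoxy)-3-prenyl-2-(trimethylsilyloxy)-1-[1-(trimethylsilyloxy)ethenyl]cyclohexa-1,3-diene | C=C(O[Si](C)(C)C)C1=C(O[Si](C)(C)C)C(CC=C(C)C)=C(OCOC)CC1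
A2 | alternative 1 | 4-formyl-2-prenylphenyl pivalate | CC(C)=CCc1cc(C=O)ccc1OC(=O)C(C)(C)C
A3 | alternative 1 | (2S)-7-(methoxymethoxy)-2-[4-(pivaloyloxy)-3-prenylphenyl]-8-prenyl-2,3,5,6-tetrahydro-4H-chromen-4-one | CC(C)=CCc1cc([C@@H]2CC(=O)C3=C(O2)C(CC=C(C)C)=C(OCOC)CC3)ccc1OC(=O)C(C)(C)C
A4 | alternative 2 | (1S)-3-[2-bromo-4-(methoxymethoxy)-3-prenylphenyl]-3-(tert-butyldimethylsilyloxy)-1-[4-(methoxymethoxy)-3-prenylphenyl]propan-1-ol | CC(C)=CCc1cc([C@@H](O)CC(O[Si](C)(C)C(C)(C)C)c2ccc(OCOC)c(CC=C(C)C)c2Br)ccc1OCOC
A5 | alternative 2 | (2S)-4-(tert-butyldimethylsilyloxy)-7,4'-bis(methoxymethoxy)-8,3'-diprenylflavan | CC(C)=CCc1cc([C@@H]2CC(O[Si](C)(C)C(C)(C)C)c3ccc(OCOC)c(CC=C(C)C)c3O2)ccc1OCOC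
A6 | alternative 3 | 1-bromo-2-fluoro-4-(methoxymethoxy)-3-prenylbenzene | CC(C)=CCc1c(OCOC)ccc(Br)c1F
A7 | alternative 3 | 4-[(2S)-4-oxooxetan-2-yl]-2-prenylphenyl pivalate | CC(C)=CCc1cc([C@@H]2CC(=O)O2)ccc1OC(=O)C(C)(C)C
A8 | alternative 3 | (S)-7-O-methoxymethyl-4'-O-pivaloylglabrol | CC(C)=CCc1cc([C@@H]2CC(=O)c3ccc(OCOC)c(CC=C(C)C)c3O2)ccc1OC(=O)C(C)(C)C
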